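The cyclohexene ring (numbered from the acetoxy carbon C1) contains the homoallylic acetate array C1(OAc)–C2H2–C3H=C4(CH3). Everything rests on cutting C1–C2 and C3=C4 together, so that C2 and C3 come from a vinylboron reagent. The precursor is acyclic: a methyl ketone tosylhydrazone with a masked neopentyl aldehyde. Its diazoalkane inserts into the boron–vinyl bond, and the tertiary allylboronic acid so formed allylates the tethered aldehyde through its terminal carbon. One operation closes the ring, fixes the trisubstituted alkene and sets the carbinol centre trans to the aryloxymethyl group. The other stereocentre, C5, comes from an iridium-catalysed asymmetric allylic alkylation.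

Key step: step 7

Assumption: the (S,S,S) antipode of the phosphoramidite ligand is taken to deliver the R centre in 7. If the sense of induction is the opposite for this substrate pair, the mirror-image ligand is used and nothing else changes.

Step 1
Reactants: 1 umbelliferone (7-hydroxy-2H-chromen-2-one); 2 racemic 2-vinyloxirane
Product: 3 7-{[(2E)-4-hydroxybut-2-en-1-yl]oxy}-2H-chromen-2-one
Conditions: Pd(PPh3)4 (2 mol %), THF, 0 °C to rt
Reagents that add atoms: none
Why: Tsuji–Trost-type opening of the vinyl epoxide, in which zerovalent palladium gives a π-allyl alkoxide that deprotonates the phenol, and because aryl ether formation is reversible under the catalyst the phenoxide should end up at the unhindered distal terminus as the linear E 1,4-adduct, with the epoxide stereocentre lost and no new one formed.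

Step 2
Reactants: 3 7-{[(2E)-4-hydroxybut-2-en-1-yl]oxy}-2H-chromen-2-one
Product: 4 methyl (2E)-4-[(2-oxo-2H-chromen-7-yl)oxy]but-2-en-1-yl carbonate
Conditions: ClCO2Me, pyridine, CH2Cl2, 0 °C
Reagents that add atoms: methyl chloroformate, COC(=O)Cl
Why: Standard O-acylation of a primary allylic alcohol with a chloroformate installs the leaving group for the allylic substitution.

Step 3
Reactants: 4 methyl (2E)-4-[(2-oxo-2H-chromen-7-yl)oxy]but-2-en-1-yl carbonate; 5 4-(2-methylprop-1-en-1-yl)morpholine
Product: 7 (3R)-2,2-dimethyl-3-{[(2-oxo-2H-chromen-7-yl)oxy]methyl}pent-4-enal, via iminium salt 6 (not isolated)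
Conditions: [Ir(cod)Cl]2 (2 mol %), (S,S,S)-O,O′-(1,1′-binaphthyl-2,2′-diyl) N,N-bis(1-phenylethyl)phosphoramidite (4 mol %), n-PrNH2 (activation), THF, rt; then AcOH/NaOAc/H2O
Reagents that add atoms: water, O
Why: Iridium-catalysed asymmetric allylic alkylation with an enamine, in which the cyclometallated iridium phosphoramidite complex ionises the carbonate, the β-carbon of the enamine attacks the substituted allyl terminus anti to the metal (branched selectivity is typical of this catalyst class), the ligand fixes the new C–H stereocentre as R, the neighbouring quaternary carbon is not stereogenic, and buffered hydrolysis of iminium salt 6 frees the aldehyde.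

Step 4
Reactants: 7 (3R)-2,2-dimethyl-3-{[(2-oxo-2H-chromen-7-yl)oxy]methyl}pent-4-enal
Product: 8 (3R)-2,2-dimethyl-3-{[(2-oxo-2H-chromen-7-yl)oxy]methyl}pent-4-ene-1,1-diyl diacetate
Conditions: Ac2O (3 equiv), Bi(OTf)3 (0.5 mol %), MeCN, rt
Reagents that add atoms: acetic anhydride, CC(=O)OC(C)=O
Why: Lewis acid-catalysed acylal (geminal diacetate) formation masks the aldehyde in a form that stands neutral and weakly acidic media but falls off under aqueous carbonate, so no separate deprotection is needed later.

Step 5
Reactants: 8 (3R)-2,2-dimethyl-3-{[(2-oxo-2H-chromen-7-yl)oxy]methyl}pent-4-ene-1,1-diyl diacetate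
Product: 9 (3R)-2,2-dimethyl-4-oxo-3-{[(2-oxo-2H-chromen-7-yl)oxy]methyl}pentane-1,1-diyl diacetate
Conditions: PdCl2 (10 mol %), Cu(OAc)2·H2O (20 mol %), O2 (1 atm), DMA–H2O 7:1, rt
Reagents that add atoms: water, O
Why: Wacker–Tsuji oxidation, in which Markovnikov hydroxypalladation of the terminal alkene gives the methyl ketone, and copper diacetate in place of copper chloride keeps the medium close to neutral so that the acylal and the centre next to the new ketone are not touched.

Step 6
Reactants: 9 (3R)-2,2-dimethyl-4-oxo-3-{[(2-oxo-2H-chromen-7-yl)oxy]methyl}pentane-1,1-diyl diacetate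
Product: 10 (3S,4E)-2,2-dimethyl-4-[2-(4-methylbenzenesulfonyl)hydrazinylidene]-3-{[(2-oxo-2H-chromen-7-yl)oxy]methyl}pentane-1,1-diyl diacetate (same spatial arrangement as in 9; the descriptor changes with the priorities)
Conditions: TsNHNH2 (1.1 equiv), PPTS (5 mol %), 4 Å MS, THF, 45 °C
Reagents that add atoms: 4-methylbenzenesulfonohydrazide, Cc1ccc(cc1)S(=O)(=O)NN
Why: Hydrazone condensation at the only free carbonyl group gives the E-tosylhydrazone, while the aprotic solvent and the weak acid spare the acylal and limit the ene-hydrazine tautomerisation that would erode the adjacent stereocentre.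

Step 7
Reactants: 10 (3S,4E)-tosylhydrazone diacetate; 11 2,4,6-trivinylcyclotriboroxane–pyridine complex
Product: 15 7-{[(1R,5R)-5-hydroxy-2,6,6-trimethylcyclohex-2-en-1-yl]methoxy}-2H-chromen-2-one, via aldehyde hydrazone 12 (not isolated), via diazoalkane 13 (not isolated), via allylboronic acid 14 (not isolated)
Conditions: 11 (0.7 equiv), K2CO3 (4 equiv), H2O (3 equiv), 1,4-dioxane, 110 °C (sealed tube); then aq. citric acid
Reagents that add atoms: none
Why: Proposed new method: carbonate and water first strip the two acetates from the acylal (12), the tosylhydrazone salt loses sulfinate in a Bamford–Stevens fragmentation to diazoalkane 13, and the diazo carbon binds the boron of vinylboronic acid and receives the vinyl group by 1,2-shift with loss of N2 (first new C–C bond), giving the tertiary allylboronic acid 14. Compound 14 then attacks the tethered aldehyde through its terminal CH2 (γ-selective allylboration, second new C–C bond), which moves the double bond into the trisubstituted ring position and leaves boron on oxygen. The closest known reaction types are the metal-free coupling of N-tosylhydrazones with alkenylboronic acids, its three-component version in which the transient allylboronic acid is trapped by an added aldehyde, and domino carbocyclisations in which it is trapped by a tethered nitrile; new here are the unsubstituted vinyl donor and a tethered aldehyde that puts all three allyl carbons into the ring. The six-membered carbocycle closes 6-exo-trig at the carbonyl group with the allyl unit endocyclic, through a boat-shaped six-centre array in which the B–O link bridges the 1,4-positions (bicyclo[2.2.2]octane-like). The new carbinol centre is controlled by the existing one: boron binds the diazo carbon anti to the CMe2CHO group (Felkin–Anh-type, H next to CH3), oxygen must end on the ring face that held boron, and the aryloxymethyl group points to the slim CH=CH bridge rather than to the B(OH)2–O bridge, so O and CH2OAr should end up trans, (1R,5R). The step needs γ- over α-attack, ring closure faster than protodeboronation or 1,3-boron shift, and diazo formation at the ketone carbon only; the alternative closure would give a cyclobutane, the aldehyde sits four atoms away and cannot enolise, and it stays masked until the hydrazone is in place.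

Step 8
Reactants: 15 7-{[(1R,5R)-5-hydroxy-2,6,6-trimethylcyclohex-2-en-1-yl]methoxy}-2H-chromen-2-one
Product: 16 (1R,5R)-4,6,6-trimethyl-5-{[(2-oxo-2H-chromen-7-yl)oxy]methyl}cyclohex-3-en-1-yl acetate (target)
Conditions: Ac2O, Et3N, DMAP (cat.), CH2Cl2, rt
Reagents that add atoms: acetic anhydride, CC(=O)OC(C)=O
Why: DMAP-catalysed acetylation (nucleophilic catalysis) esterifies the hindered secondary alcohol with retention, since the C–O bond is not touched.

Compound list
1 | umbelliferone (7-hydroxy-2H-chromen-2-one) | Oc1ccc2ccc(=O)oc2c1 | starting material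
2 | racemic 2-vinyloxirane | C=CC1CO1 | starting material
3 | 7-{[(2E)-4-hydroxybut-2-en-1-yl]oxy}-2H-chromen-2-one | OC/C=C/COc1ccc2ccc(=O)oc2c1 | intermediate
4 | methyl (2E)-4-[(2-oxo-2H-chromen-7-yl)oxy]but-2-en-1-yl carbonate | COC(=O)OC/C=C/COc1ccc2ccc(=O)oc2c1 | intermediate
5 | 4-(2-methylprop-1-en-1-yl)morpholine | CC(C)=CN1CCOCC1 | starting material
6 | 4-[(3R)-2,2-dimethyl-3-{[(2-oxo-2H-chromen-7-yl)oxy]methyl}pent-4-en-1-ylidene]morpholin-4-ium methyl carbonate | C=C[C@@H](COc1ccc2ccc(=O)oc2c1)C(C)(C)C=[N+]1CCOCC1.COC([O-])=O | intermediate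
7 | (3R)-2,2-dimethyl-3-{[(2-oxo-2H-chromen-7-yl)oxy]methyl}pent-4-enal | C=C[C@@H](COc1ccc2ccc(=O)oc2c1)C(C)(C)C=O | intermediate
8 | (3R)-2,2-dimethyl-3-{[(2-oxo-2H-chromen-7-yl)oxy]methyl}pent-4-ene-1,1-diyl diacetate | C=C[C@@H](COc1ccc2ccc(=O)oc2c1)C(C)(C)C(OC(C)=O)OC(C)=O | intermediate
9 | (3R)-2,2-dimethyl-4-oxo-3-{[(2-oxo-2H-chromen-7-yl)oxy]methyl}pentane-1,1-diyl diacetate | CC(=O)[C@@H](COc1ccc2ccc(=O)oc2c1)C(C)(C)C(OC(C)=O)OC(C)=O | intermediate
10 | (3S,4E)-2,2-dimethyl-4-[2-(4-methylbenzenesulfonyl)hydrazinylidene]-3-{[(2-oxo-2H-chromen-7-yl)oxy]methyl}pentane-1,1-diyl diacetate | C/C(=N\NS(=O)(=O)c1ccc(C)cc1)[C@@H](COc1ccc2ccc(=O)oc2c1)C(C)(C)C(OC(C)=O)OC(C)=O | intermediate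
11 | 2,4,6-trivinylcyclotriboroxane–pyridine complex | C=CB1OB(C=C)OB(C=C)O1.c1ccncc1 | starting material
12 | N′-[(2E,3S)-4,4-dimethyl-5-oxo-3-{[(2-oxo-2H-chromen-7-yl)oxy]methyl}pentan-2-ylidene]-4-methylbenzenesulfonohydrazide | C/C(=N\NS(=O)(=O)c1ccc(C)cc1)[C@@H](COc1ccc2ccc(=O)oc2c1)C(C)(C)C=O | intermediate
13 | (3S)-4-diazo-2,2-dimethyl-3-{[(2-oxo-2H-chromen-7-yl)oxy]methyl}pentanal | CC(=[N+]=[N-])[C@@H](COc1ccc2ccc(=O)oc2c1)C(C)(C)C=O | intermediate
14 | [(3R,4R)-3,5,5-trimethyl-6-oxo-4-{[(2-oxo-2H-chromen-7-yl)oxy]methyl}hex-1-en-3-yl]boronic acid | C=C[C@](C)(B(O)O)[C@@H](COc1ccc2ccc(=O)oc2c1)C(C)(C)C=O | intermediate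
15 | 7-{[(1R,5R)-5-hydroxy-2,6,6-trimethylcyclohex-2-en-1-yl]methoxy}-2H-chromen-2-one | O[C@@H]1CC=C(C)[C@@H](COc2ccc3ccc(=O)oc3c2)C1(C)C | intermediate
16 | (1R,5R)-4,6,6-trimethyl-5-{[(2-oxo-2H-chromen-7-yl)oxy]methyl}cyclohex-3-en-1-yl acetate | CC(=O)O[C@@H]1CC=C(C)[C@@H](COc2ccc3ccc(=O)oc3c2)C1(C)C | target

Total step count: 8. Longest linear sequence: 8 (steps 1 to 8).

Steps most likely to fail

**Step 7.** Ring closure through the strained boat array may be slow. Protodeboronation, 1,3-boron shift or a 1,2-hydrogen shift of the diazoalkane could then take over. Facial selectivity at the boron–carbon bond formation may also be low. The fallback uses known chemistry, sets out from 7 and comes back at 16.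
- Wacker–Tsuji oxidation of 7 under the conditions of step 5 gives the keto aldehyde F1.
- Brown allylation with Ipc2B(allyl) made from (−)-α-pinene (Et2O, −78 °C, NaBO3 work-up) takes the aldehyde only and sets the carbinol centre by reagent control, giving the homoallylic alcohol F2.
- Ac2O/DMAP gives the keto acetate F3.
- Takai–Lombardo methylenation (Zn, CH2Br2, TiCl4, CH2Cl2) converts the ketone without base into the diene acetate F4.
- Ring-closing metathesis with the second-generation Grubbs catalyst RuCl2(=CHPh)(PCy3)(H2IMes) in toluene at 80 °C closes the trisubstituted alkene and gives 16.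

**Step 3.** The bulky enamine may attack the unsubstituted allyl terminus, the allylic aryl ether end may ionise in competition, or the enantioselectivity may be insufficient. The fallback replaces catalysis by auxiliary control, sets out from 1 and comes back at 9.
- Commercial 3,3-dimethylpent-4-enoic acid is loaded on (S)-4-benzyloxazolidin-2-one (PivCl, Et3N, LiCl) to give the imide F5.
- An Evans syn aldol reaction (Bu2BOTf, Et3N, then acetaldehyde) sets the centre and gives the aldol F6.
- LiBH4 gives the diol F7.
- Mitsunobu etherification with 1 (PPh3, DIAD) at the primary hydroxyl gives the aryl ether alcohol F8.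
- Dess–Martin oxidation gives the methyl ketone F9.
- Lemieux–Johnson cleavage of the vinyl group (OsO4 cat., NaIO4) gives the keto aldehyde F1.
- Ac2O/Bi(OTf)3 as in step 4, which leaves ketones alone, gives 9.

**Step 5.** Hydroxypalladation next to the crowded branched carbon may be slow, the regiochemistry may drift towards the aldehyde, or the acylal may hydrolyse. The fallback changes to radical hydration, sets out from 8 and comes back at 9.
- Mukaiyama hydration (Co(acac)2, PhSiH3, O2, THF) gives the secondary alcohol F10 as a mixture of carbinol epimers.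
- Dess–Martin oxidation gives 9.

Further compounds
F1 | step 7 | (3R)-2,2-dimethyl-4-oxo-3-{[(2-oxo-2H-chromen-7-yl)oxy]methyl}pentanal | CC(=O)[C@@H](COc1ccc2ccc(=O)oc2c1)C(C)(C)C=O
F2 | step 7 | 7-{[(2R,4R)-2-acetyl-4-hydroxy-3,3-dimethylhept-6-en-1-yl]oxy}-2H-chromen-2-one | CC(=O)[C@@H](COc1ccc2ccc(=O)oc2c1)C(C)(C)[C@H](O)CC=C
F3 | step 7 | (4R,6R)-6-acetyl-5,5-dimethyl-7-[(2-oxo-2H-chromen-7-yl)oxy]hept-1-en-4-yl acetate | CC(=O)[C@@H](COc1ccc2ccc(=O)oc2c1)C(C)(C)[C@H](OC(C)=O)CC=C
F4 | step 7 | (4R,6R)-5,5,7-trimethyl-6-{[(2-oxo-2H-chromen-7-yl)oxy]methyl}octa-1,7-dien-4-yl acetate | C=C(C)[C@@H](COc1ccc2ccc(=O)oc2c1)C(C)(C)[C@H](OC(C)=O)CC=C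
F5 | step 3 | (4S)-4-benzyl-3-(3,3-dimethylpent-4-enoyl)-1,3-oxazolidin-2-one | C=CC(C)(C)CC(=O)N1[C@@H](Cc2ccccc2)COC1=O
F6 | step 3 | (4S)-4-benzyl-3-[(2S,3R)-3-hydroxy-2-(2-methylbut-3-en-2-yl)butanoyl]-1,3-oxazolidin-2-one | C[C@@H](O)[C@@H](C(=O)N1[C@@H](Cc2ccccc2)COC1=O)C(C)(C)C=C
F7 | step 3 | (2R,3R)-3-(hydroxymethyl)-4,4-dimethylhex-5-en-2-ol | C[C@@H](O)[C@@H](CO)C(C)(C)C=C
F8 | step 3 | 7-{[(2R,3R)-3-hydroxy-2-(2-methylbut-3-en-2-yl)butyl]oxy}-2H-chromen-2-one | C[C@@H](O)[C@@H](COc1ccc2ccc(=O)oc2c1)C(C)(C)C=C
F9 | step 3 | 7-{[(2R)-2-acetyl-3,3-dimethylpent-4-en-1-yl]oxy}-2H-chromen-2-one | CC(=O)[C@@H](COc1ccc2ccc(=O)oc2c1)C(C)(C)C=C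
F10 | step 5 | (3R)-4-hydroxy-2,2-dimethyl-3-{[(2-oxo-2H-chromen-7-yl)oxy]methyl}pentane-1,1-diyl diacetate (both carbinol epimers) | CC(O)[C@@H](COc1ccc2ccc(=O)oc2c1)C(C)(C)C(OC(C)=O)OC(C)=O
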